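**Retrosynthetic overview**

1. Last disconnection: both C8–CH2 bonds of the gem-diprenyl carbon. Dearomatised ring A goes back to aromatic 6-benzoyl-5,7-dihydroxy-2,2-dimethyl-2H-chromene and two prenyl bromides.
2. Key disconnection: pyran ring B (O1, C2, C3, C4, C4a, C8a) goes back to the furan ring of 5-benzoyl-4,6-dihydroxybenzofuran by removing C2 with its two methyl groups. In the forward direction a CMe2 unit is placed on the furan C2=C3 bond as a cyclopropane, and strain release moves O1 from the old furan C2 onto the new carbon (five-membered to six-membered ring).
3. Enabling feature (benzofuran numbering): the furan C2=C3 enol-ether bond lies between O1 and C3a of phloroglucinol ring A. O1 is an aryloxide para to the benzoyl C=O and so a good leaving group, the C4 and C6 oxygens of ring A carry positive charge at C3, and the C4 oxygen, peri to C3, holds the zinc carbenoid.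
4. Furan: O-alkylation of the para OH of 2,4,6-trihydroxybenzophenone with bromoacetaldehyde diethyl acetal, then cyclodehydration. This fixes O1 para to the benzoyl group.
5. Order of rings: ring A (bought, aromatic), furan, transient cyclopropane, ring B, then dearomatisation of ring A.

Key step: step 3

Assumption: 2,4,6-trihydroxybenzophenone, bromoacetaldehyde diethyl acetal, 2,2-diiodopropane and prenyl bromide are taken as catalogue chemicals; the target and all isolated intermediates are achiral, so no configuration has to be set.

Step 1
Reactants: 1 2,4,6-trihydroxybenzophenone; 2 bromoacetaldehyde diethyl acetal (2-bromo-1,1-diethoxyethane)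
Product: 3 [4-(2,2-diethoxyethoxy)-2,6-dihydroxyphenyl](phenyl)methanone
Conditions: K2CO3 (1.1 equiv), NaI (cat.), DMF, 90 °C
Reagents that add atoms: bromoacetaldehyde diethyl acetal, CCOC(CBr)OCC
Why: Williamson ether synthesis in which one equivalent of weak base should deprotonate only the most acidic, non-chelated 4-OH (para to the benzoyl group), the two ortho OH groups being held in hydrogen bonds to the C=O, so the primary bromide should alkylate O4 alone and no stereocentre is formed.

Step 2
Reactants: 3 [4-(2,2-diethoxyethoxy)-2,6-dihydroxyphenyl](phenyl)methanone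
Product: 4 (4,6-dihydroxy-1-benzofuran-5-yl)(phenyl)methanone
Conditions: Amberlyst-15, toluene, 110 °C, ethanol distilled off
Reagents that add atoms: none
Why: Acid-catalysed cyclodehydration of an aryloxyacetaldehyde acetal (intramolecular Friedel–Crafts hydroxyalkylation, then loss of the second ethanol), the standard benzofuran synthesis, in which the oxocarbenium ion attacks one of the two equivalent, strongly activated ring carbons ortho to the ether oxygen, so only one benzofuran can form and O1 stays para to the benzoyl group.

Step 3
Reactants: 4 (4,6-dihydroxy-1-benzofuran-5-yl)(phenyl)methanone; 5 2,2-diiodopropane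
Product: 8 (5,7-dihydroxy-2,2-dimethyl-2H-chromen-6-yl)(phenyl)methanone, via cyclopropa[b]benzofuran 6 (not isolated), via vinyl ortho-quinone methide 7 (not isolated)
Conditions: Et2Zn (4 equiv), Me2CI2 (2 equiv), ClCH2CH2Cl, 0 °C to rt, then 60 °C
Reagents that add atoms: 2,2-diiodopropane, CC(C)(I)I
Why: Proposed new method: Et2Zn and 5 should give EtZnCMe2I, whose ethyl group is protonated off by the acidic C4–OH of 4 to leave an aryloxyzinc carbenoid ArOZnCMe2I peri to furan C3, and this should deliver CMe2 to the electron-rich furan C2=C3 bond by a concerted [2+1] closure of the three-membered ring of 6; the closest known reaction type is the Simmons–Smith gem-dimethylcyclopropanation of allylic alcohols with Et2Zn/Me2CI2, together with the known gain in reactivity when a zinc carbenoid carries an acidic aryloxide ligand. In 6 the old C2–O1 bond is a cyclopropyl C–O bond whose aryloxide is para to the benzoyl C=O, so on warming with the ZnI2 formed in the flask it should ionise while the distal CMe2–C3 bond opens in the disrotatory cyclopropyl-to-allyl sense, the charge being shared by the tertiary CMe2 end and the C4/C6 oxygens of ring A, which is the unravelling known for cyclopropanated furans and is driven by loss of the cyclopropane strain. Since O1 and C3a are cis on the cyclopropane, both rotate inward and 7 arises with the Z exocyclic C=C and an s-cis diene, so that O1 closes onto CMe2 by a thermal disrotatory oxa-6π electrocyclisation, the ring-closing event of ortho-quinone-methide chromene syntheses, which re-aromatises ring A and builds the six-membered ring from the five furan atoms plus the new carbon. The two stereocentres of cis-fused racemic 6 vanish again, so 8 has none to control. The step needs attack on the furan C2=C3 bond and not on the benzoyl C=O or the arene (only the enol-ether bond is nucleophilic enough and it sits next to the zinc-bearing oxygen), a single insertion (C3=C4 of 8 is shielded by the quaternary C2), closure on O1 and not on the neighbouring C5 oxygen (set by the Z geometry, closure being faster than C=C rotation), and aprotic conditions until the expansion is complete, because protolysis of 6 would end in isopropylbenzofurans.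

Step 4
Reactants: 8 (5,7-dihydroxy-2,2-dimethyl-2H-chromen-6-yl)(phenyl)methanone; 9 prenyl bromide (1-bromo-3-methylbut-2-ene)
Product: 11 6-benzoyl-7-hydroxy-2,2-dimethyl-8,8-bis(3-methylbut-2-en-1-yl)-2H-chromen-5(8H)-one (target), via 8-prenylchromene 10 (not isolated)
Conditions: prenyl bromide (2.5 equiv), KOH, H2O, 0 °C to rt
Reagents that add atoms: prenyl bromide, CC(C)=CCBr
Why: Alkylative dearomatisation of an acylphloroglucinol, in which the phenolate of 8 should take the soft allylic bromide at its only free ring carbon C8 to give 10 and the phenolate of 10 should be alkylated again at the same carbon, because attack at C6 would break the benzoyl chelate, as in the prenylation of acylphloroglucinols to the gem-diprenyl hop beta-acids; C8 carries two identical groups, so no stereocentre arises.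

**Compound list**

1 | 2,4,6-trihydroxybenzophenone | O=C(c1ccccc1)c1c(O)cc(O)cc1O | starting material
2 | bromoacetaldehyde diethyl acetal | CCOC(CBr)OCC | starting material
3 | [4-(2,2-diethoxyethoxy)-2,6-dihydroxyphenyl](phenyl)methanone | CCOC(COc1cc(O)c(C(=O)c2ccccc2)c(O)c1)OCC | intermediate
4 | (4,6-dihydroxy-1-benzofuran-5-yl)(phenyl)methanone | O=C(c1ccccc1)c1c(O)cc2occc2c1O | intermediate
5 | 2,2-diiodopropane | CC(C)(I)I | starting material
6 | 5-benzoyl-4,6-dihydroxy-substituted 1,1-dimethyl-1a,6b-dihydro-1H-cyclopropa[b]benzofuran (oxygen positions in the numbering of 4; cis-fused, racemic, not isolated) | CC1(C)C2Oc3cc(O)c(C(=O)c4ccccc4)c(O)c3C12 | intermediate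
7 | (Z)-4-benzoyl-3,5-dihydroxy-6-(3-methylbut-2-enylidene)cyclohexa-2,4-dien-1-one (side chain syn to the ring C=O, not isolated) | CC(C)=C/C=C1\C(=O)C=C(O)C(C(=O)c2ccccc2)=C1O | intermediate
8 | (5,7-dihydroxy-2,2-dimethyl-2H-chromen-6-yl)(phenyl)methanone | CC1(C)C=Cc2c(O1)cc(O)c(C(=O)c1ccccc1)c2O | intermediate
9 | prenyl bromide | CC(C)=CCBr | starting material
10 | [5,7-dihydroxy-2,2-dimethyl-8-(3-methylbut-2-en-1-yl)-2H-chromen-6-yl](phenyl)methanone (not isolated) | CC(C)=CCc1c(O)c(C(=O)c2ccccc2)c(O)c2C=CC(C)(C)Oc12 | intermediate
11 | 6-benzoyl-7-hydroxy-2,2-dimethyl-8,8-bis(3-methylbut-2-en-1-yl)-2H-chromen-5(8H)-one | CC(C)=CCC1(CC=C(C)C)C(O)=C(C(=O)c2ccccc2)C(=O)C2=C1OC(C)(C)C=C2 | target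

Total step count: 4. Longest linear sequence: 4 steps (1, 3, 4, 8, 11).

**Steps most likely to fail**

**Step 3.**
- Risk: the hindered isopropylidene carbenoid may decay by beta-elimination before it is transferred. The cyclopropane may be opened by adventitious protons in the wrong sense. The new C3=C4 bond may be cyclopropanated a second time.
- Fallback (known reaction types, again a five-to-six ring expansion): it sets out from 1 and comes back at 8.
- Mono-C-prenylation of 1 with one equivalent of 9 in aqueous KOH should give 3-prenyl-2,4,6-trihydroxybenzophenone F1.
- Epoxidation with mCPBA (NaHCO3 buffer) and 5-exo opening of the epoxide by the free 4-OH should give the racemic hydroxyisopropyl-dihydrobenzofuran F2.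
- SOCl2/pyridine should ionise the tertiary alcohol, the ring oxygen should bridge to a bicyclic oxonium ion, and chloride should open it at the secondary carbon. This is the ring expansion known for 2-(1-sulfonyloxyalkyl)tetrahydrofurans, and it should give the racemic 3-chlorochroman F3.
- DBU then removes HCl across C3–C4 to give 8.

**Step 4.**
- Risk: O-alkylation of the phenolates may compete, and the reaction may stall after the first prenylation because of crowding at C8.
- Fallback: it sets out from 8 and comes back at 11.
- Tsuji–Trost allylation with allyl methyl carbonate and Pd(PPh3)4 uses a smaller, softer pi-allyl electrophile that favours carbon. It should give the 8,8-diallyl compound F4.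
- Double cross-metathesis of F4 with 2-methylbut-2-ene and the second-generation Grubbs catalyst, (H2IMes)(PCy3)Cl2Ru=CHPh, should turn both allyl groups into prenyl groups. The C3=C4 bond is protected by the neighbouring quaternary C2.

**Step 2.**
- Risk: the liberated oxocarbenium ion may condense intermolecularly with a second electron-rich ring, and the benzofuran may oligomerise under acid.
- Fallback: it sets out from 1 and comes back at 4.
- Allyl bromide/K2CO3 should give the 4-O-allyl ether F5.
- Thermal aromatic Claisen rearrangement should give 3-allyl-2,4,6-trihydroxybenzophenone F6.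
- Lemieux–Johnson cleavage (OsO4 cat., NaIO4) should give the aldehyde, which closes with the free, non-chelated 4-OH to the racemic lactol F7.
- A trace of TsOH at room temperature should dehydrate F7 to 4, so the carbon–carbon bond is made pericyclically and strong acid is avoided.

**Further compounds**

F1 | step 3 | 3-prenyl-2,4,6-trihydroxybenzophenone | CC(C)=CCc1c(O)cc(O)c(C(=O)c2ccccc2)c1O
F2 | step 3 | [4,6-dihydroxy-2-(2-hydroxypropan-2-yl)-2,3-dihydro-1-benzofuran-5-yl](phenyl)methanone, racemic | CC(C)(O)C1Cc2c(O1)cc(O)c(C(=O)c1ccccc1)c2O
F3 | step 3 | (3-chloro-5,7-dihydroxy-2,2-dimethylchroman-6-yl)(phenyl)methanone, racemic | CC1(C)Oc2cc(O)c(C(=O)c3ccccc3)c(O)c2CC1Cl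
F4 | step 4 | 8,8-diallyl-6-benzoyl-7-hydroxy-2,2-dimethyl-2H-chromen-5(8H)-one | C=CCC1(CC=C)C(O)=C(C(=O)c2ccccc2)C(=O)C2=C1OC(C)(C)C=C2
F5 | step 2 | [4-(allyloxy)-2,6-dihydroxyphenyl](phenyl)methanone | C=CCOc1cc(O)c(C(=O)c2ccccc2)c(O)c1
F6 | step 2 | 3-allyl-2,4,6-trihydroxybenzophenone | C=CCc1c(O)cc(O)c(C(=O)c2ccccc2)c1O
F7 | step 2 | (2,4,6-trihydroxy-2,3-dihydro-1-benzofuran-5-yl)(phenyl)methanone (lactol), racemic | OC1Cc2c(O1)cc(O)c(C(=O)c1ccccc1)c2O
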